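## Structural features

Jaspic acid joins a bicyclic terpenoid to an arene: a trans-fused decalin (ring A = C1–C5 and C10; ring B = C5–C10) carries at C9 a methylene carbon (C11) that is bonded to C3 of a 4-hydroxybenzoic acid. Ring A holds a quaternary C4 with a methyl group (α) and a 4-methylpent-3-enyl chain (β, axial); ring B holds the C7=C8 double bond with a methyl group on C8; the C10 methyl group is β and the C5 hydrogen α. The four stereocentres C4, C5, C10 and C9 form an unbroken chain, two of them (C4, C10) are quaternary, and both the C4 chain and the C9 benzyl group lie on the face of the C10 methyl group, the first 1,3-diaxial to it and the second on the neighbouring carbon. Fragile groups are the two trisubstituted alkenes (acids, electrophilic and allylic oxidants), the allylic C9–H (migration of the alkene to C8=C9 would erase that stereocentre) and, above all, the free ortho-hydroxybenzyl unit next to the C7=C8 bond, which closes to a chromane under acid. The arene is simple; the real difficulty is to place carbon substituents on the hindered β-face at C4 and C9 and to obtain one enantiomer from achiral materials. The key step exploits the fact that C10 is flanked by C5 and C9, both of which can be carbonyl carbons of one symmetrical cyclohexane-1,3-dione, and that C4 and C5 form an enone retron once C3 is a ketone: closing the C4=C5 bond of ring A on one of two enantiotopic carbonyls makes C10 stereogenic. Once C10 is fixed, C5 and C4 follow from it in one reductive alkylation and C9 follows through a relay over C7.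

## Logic of the disconnections

34 ⇒ 33. The phenolic O–H and the carboxylic O–H are exchanged for O–CH3 bonds. The free phenol must not meet acid while the C7=C8 alkene is present, and the earlier enolate and radical steps need both acidic groups masked. The gain is a neutral, robust arene; the demand is a non-acidic removal of both methyl groups in one operation.

33 ⇒ 31. A carboxyl group is added to C11. This turns the benzylic methylene into the α-carbon of an arylacetic acid, the retron of an ester enolate rearrangement, at the price of one carbon that must leave again. The forward step must remove it under neutral conditions without touching either alkene or C9.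

31 ⇒ 28. The C9–C11 bond is cut, the C7–O bond is restored and the alkene moves from C7=C8 to C8=C9. Carbon has to reach the β-face of C9 beside the quaternary C10, which an intermolecular reagent would avoid, whereas a [3,3] shift is intramolecular and suprafacial. The C9 stereocentre is traded for a carbinol centre at C7. The forward step needs the C7 oxygen to be β and a ketene acetal that forms in the presence of the benzoate ester.

28 ⇒ 25 + 27, and 27 ⇒ 26. The ester C7–O bond is cut, which makes the route convergent; the aryl–CO2CH3 bond of 27 is cut back to the C–Br bond of 26. Because the oxygen of 25 is α, the forward esterification must invert C7; the carbonylation must tolerate the free acetic acid side chain.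

25 ⇒ 23 ⇒ 22. In going back from 25 to 23, C9 regains its carbonyl and the C8–O bond is re-formed; from 23 to 22 the epoxide C7–O and C8–O bonds are cut. The annulation leaves oxygen on C9 while the sigmatropic step needs it on C7; a 1,3-transposition through nucleophilic epoxidation oxidises ring B without touching the electron-rich side-chain alkene. The forward steps need facial control at C7 and hydrazone formation at a crowded carbonyl.

22 ⇒ 20 ⇒ 18. The C7=C8 unsaturation and then the C8–CH3 bond are removed. Both come from the C9 ketone, whose only enolizable side is C8, so regiochemistry is not in question; the gain is an unsubstituted ring B. The forward steps need mono-methylation and a dehydrogenation that gives the endocyclic enone.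

18 ⇒ 15. A carbonyl is put back on C3 and the C9 ketone is masked as a ketal. The C3 oxygen is the retron of the ring A annulation and the activating group for quaternisation of C4. In the forward sense it must be removed from a neopentyl position, and the ketal must then be opened without hydrating the alkene.

15 ⇒ 13 ⇒ 12. The C4–CH3 and C5–H bonds are cut together, regenerating the C4=C5 enone, and the ketal C9–O bonds are cut. Two of four stereocentres vanish at once and C10 remains as the only one. The forward reductive methylation must give the trans fusion, trap the enolate at C4 only and deliver methyl to the α-face; the ketalization must distinguish the two carbonyls.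

12 ⇒ 10. The C4=C5 bond is cut (aldol condensation retron), which opens ring A and leaves an achiral triketone with two enantiotopic ring carbonyls. This is the strategic cut: it removes the last stereocentre and a ring, and places the C4 side chain in an acyclic ketone that is easy to assemble. The forward step must choose one carbonyl with a chiral catalyst and form the enamine on the substituted side of the chain ketone.

10 ⇒ 8 + 9. The C1–C10 bond is cut (Michael retron of the 1,5-dicarbonyl unit). The forward step must alkylate carbon, not oxygen, and avoid polymerisation of the enone.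

8 ⇒ 5 + 6, 5 ⇒ 4, 4 ⇒ 3 ⇒ 1 + 2. The vinyl–carbonyl bond is cut to an acyl donor and a vinyl nucleophile; the acyl donor is traced through the ester to a malonate, and the bond between the malonate carbon and the homoallylic CH2 is cut. The forward steps must stop the vinyl addition at the ketone stage and keep the alkylation of 1 at the mono stage.

## Other disconnections considered

Alternative 1: The cut runs on both sides of C11 (C9–C11 and C11–aryl), with C11 at the ketone oxidation level. In the forward step the enol triflate A1, carbon monoxide and the aryl boronate A2 would be joined by a Pd(OAc)2/phosphine-catalysed carbonylative Suzuki–Miyaura coupling to the aryl enone A3. γ-Deprotonation and kinetic protonation at C9 would then move the alkene to C7=C8, and the C11 oxygen would be removed.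
- In favour: it is convergent and forms two skeletal bonds in one operation at a trigonal carbon, where the neighbouring quaternary C10 hinders less than at a tetrahedral C9. It uses the C9 carbonyl where the annulation leaves it, so no oxygen transposition to C7 is needed.
- Against: the C9 configuration would depend on the face from which a proton reaches a dienolate; the less hindered α-face is the right one, but nothing enforces it. The new stereocentre would stay α to a ketone until C11 is deoxygenated, inviting reconjugation or epimerisation. Direct coupling without CO insertion competes at a hindered tetrasubstituted triflate, and a non-acidic benzylic deoxygenation costs two further steps.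
- Comparison: structurally both reach the same decalin, but this alternative does not address C4, C5 and C10, so it is an endgame and not a substitute for the annulation. Mechanistically it replaces a suprafacial transfer of chirality from C7 to C9 by a reagent-controlled protonation. In step count it is equal to, or one operation shorter than, steps 11–13 and 15–17, and equal in convergence. The chosen plan is preferred only because the stereochemical course of its pericyclic step is fixed by the C7 configuration; this alternative serves as the fallback for step 16.

Alternative 2: The cut removes C8 and its methyl group from ring B by breaking C7–C8 and C8–C9, leading back to the trans-hydrindanone A4. In the forward step the silyl enol ether A5 would be cyclopropanated by chloro(methyl)carbene (1,1-dichloroethane, n-BuLi), and the chlorocyclopropane would open with loss of chloride and silyl to the ring-expanded 2-methyl enone A6.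
- In favour: one operation brings in C8, its methyl group and the C7=C8 unsaturation with unambiguous regiochemistry. The chosen route needs steps 10 and 11 for this, so here the alternative is the better.
- Against: the difficulty moves into A4, a trans-fused hydrindanone with two quaternary carbons (C4, C10), for which no equally direct enantioselective annulation is at hand. The side chain is carried as a silyl ether stub that needs deprotection, oxidation and olefination, and the carbenoid requires n-BuLi.
- Comparison: structurally, ring B comes ready-made from 9 in the chosen plan and must be grown here. Mechanistically, carbene addition and cyclopropane opening set no stereocentre, so all stereocontrol rests on A4, whereas the chosen key step creates C10. In step count, one step saved at C8 stands against at least three for the side chain plus the unspecified synthesis of A4. A6 corresponds to 22 with an unfinished side chain, so both plans would share the same endgame.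

Alternative 3: The cut is C1–C10 on an aromatic precursor, the dimethylphenol A7, in which ring B is still an arene and its C5 carries a 2-oxobut-3-enyl tether. In the forward step a chiral catalyst pairing with the phenolate of A7 would direct the para carbon C10 to the enone terminus C1 in a 6-endo Michael addition that closes ring A and gives the dienone A8.
- In favour: like the chosen key step it creates C10, and only C10, catalytically from an achiral precursor; on this point the two are equal. A8 already holds the C8 methyl group, the C8=C9 alkene and an oxygen at C7, the array the chosen route needs steps 10–13 and an inversion to reach; on this point the alternative is the better.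
- Against: ring A arrives empty. Both C4 substituents would have to be introduced by successive alkylations next to the C3 ketone, with C2 and oxygen competing and the larger group required axial. The C5=C6 bond would have to be reduced to the trans fusion beside a quaternary C4, C3 must be deoxygenated, and two ketones and two enone units must be told apart throughout. The dearomatization of A7 must also beat O-alkylation and ortho attack.
- Comparison: structurally, the chosen plan builds ring A with the C4 chain in place and lets one reductive methylation set C4 and C5, whereas the alternative finishes ring B and leaves ring A for later. Mechanistically, enamine aldol desymmetrization stands against enantiofacial attack on a prochiral arene carbon, each with one catalyst-controlled event. In step count, the saving of about four ring B steps is likely offset by the C4 dialkylation, the alkene reduction and the redox adjustments, so no clear gain is foreseen.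

Key step: step 6

Numbering: labdane-type numbering is used for the bicyclic part (ring A = C1–C5 and C10; ring B = C5–C10; C11 = benzylic carbon); β is the face of the C10 methyl group, α the opposite face.

Assumption: the alkaline epoxidation of step 12 is taken to occur on the α-face (axial attack at C7, anti to the C10 methyl group), which is why the esterification of step 15 is run with inversion at C7.

Check of structures: the (S) configuration at C10 of 12 places the angular methyl group on the same face as in the target and is the sense expected from L-amino acids; the constitutions of 10 and 12 are consistent with the ring A closure and need no correction.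

## Route

Step 1
Reactants: 1 diethyl malonate; 2 5-bromo-2-methylpent-2-ene
Product: 3 diethyl 2-(4-methylpent-3-en-1-yl)malonate
Conditions: NaOEt, EtOH, reflux (1 in excess)
Reagents that add atoms: none
Why: Malonic ester alkylation: the sodium enolate of 1 displaces the primary homoallylic bromide by SN2; excess 1 keeps dialkylation low and the weakly basic nucleophile limits E2 loss of HBr from 2.

Step 2
Reactants: 3 diethyl 2-(4-methylpent-3-en-1-yl)malonate
Product: 4 ethyl 6-methylhept-5-enoate
Conditions: NaCl, H2O, DMSO, 160 °C
Reagents that add atoms: none
Why: Krapcho dealkoxycarbonylation removes one ester group as CO2 and ethanol under neutral conditions, sparing the trisubstituted alkene that an acidic hydrolysis–decarboxylation could hydrate.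

Step 3
Reactants: 4 ethyl 6-methylhept-5-enoate
Product: 5 N-methoxy-N,6-dimethylhept-5-enamide
Conditions: MeNH(OMe)·HCl, i-PrMgCl, THF, −20 → 0 °C
Reagents that add atoms: N,O-dimethylhydroxylamine hydrochloride, CNOC.Cl
Why: The chloromagnesium amide formed in the flask attacks the ester (aminolysis to a Weinreb amide), and the amide product does not react further under these conditions.

Step 4
Reactants: 5 N-methoxy-N,6-dimethylhept-5-enamide; 6 vinylmagnesium bromide
Product: 8 8-methylnona-1,7-dien-3-one, via magnesium chelate 7 (not isolated)
Conditions: THF, 0 °C; inverse quench into cold 1 M HCl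
Reagents that add atoms: none
Why: Weinreb ketone synthesis: the five-membered magnesium chelate 7 holds the tetrahedral adduct until work-up so that only one vinyl group adds, and quenching into acid protonates the released N,O-dimethylhydroxylamine before it can add to the new enone.

Step 5
Reactants: 8 8-methylnona-1,7-dien-3-one; 9 2-methylcyclohexane-1,3-dione
Product: 10 2-methyl-2-(8-methyl-3-oxonon-7-en-1-yl)cyclohexane-1,3-dione
Conditions: Et3N (cat.), EtOAc, 25 → 50 °C
Reagents that add atoms: none
Why: Michael addition of the acidic 1,3-dione (as its ammonium enolate) to the vinyl ketone alkylates C2 of the dione and forms the C1–C10 bond; the new quaternary carbon is not yet stereogenic because its two ring carbonyl arms are identical.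

Step 6
Reactants: 10 2-methyl-2-(8-methyl-3-oxonon-7-en-1-yl)cyclohexane-1,3-dione
Product: 12 (8aS)-8a-methyl-5-(4-methylpent-3-en-1-yl)-3,4,8,8a-tetrahydronaphthalene-1,6(2H,7H)-dione, via ketol 11 (not isolated)
Conditions: L-phenylalanine (1 equiv), (1S)-(+)-camphor-10-sulfonic acid (0.5 equiv), DMF, 30 → 70 °C
Reagents that add atoms: none
Why: The primary amine of L-phenylalanine condenses with the unhindered acyclic C3 ketone of 10, and the sulfonic acid co-catalyst speeds iminium–enamine exchange towards C4, the only enamine position from which a six-membered ring can form. The enamine carbon C4 then adds to C5 in a chair-like 6-(enolendo)-exo-trig aldol closure that makes ring A, while the carboxylic acid of the catalyst hydrogen-bonds to the carbonyl under attack. Ketol 11 loses water under the same acidic conditions to give the conjugated C4=C5 enone. The closest known reaction type is the Hajos–Parrish–Eder–Sauer–Wiechert cyclization of 2-methyl-2-(3-oxoalkyl)cyclohexane-1,3-diones that bear a substituent on the nucleophilic carbon, for which the phenylalanine/camphorsulfonic acid pair is the usual choice. C10 is the only new stereocentre: it becomes stereogenic because one of two enantiotopic carbonyls is consumed, and the catalyst-bound transition state decides which, the L-series giving the (S)-enantiomer with the methyl group β. The selectivity needed is enantiotopic-group selection, which the mirror-symmetric substrate cannot bias and the hydrogen-bonded chiral enamine supplies; regioselectivity is secured by ring size, and the isolated trisubstituted alkene should be inert to the buffered ammonium sulfonate medium.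

Step 7
Reactants: 12 (10S)-enedione
Product: 13 C9 ethylene ketal of 12 (spiro-1,3-dioxolane at C9; C3 enone unchanged; 10S)
Conditions: HOCH2CH2OH, TsOH·H2O (cat.), 4 Å molecular sieves, CH2Cl2, rt
Reagents that add atoms: ethane-1,2-diol, OCCO
Why: Chemoselective ketalization: the saturated C9 ketone is far more electrophilic than the tetrasubstituted, conjugated C3 carbonyl, and short contact with anhydrous acid at room temperature leaves the enone in conjugation and the side-chain alkene untouched.

Step 8
Reactants: 13 C9 ethylene ketal of 12
Product: 15 9,9-ethylenedioxy-4α,10β-dimethyl-4β-(4-methylpent-3-en-1-yl)-5α-H-decalin-3-one, via lithium enolate 14 (not isolated)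
Conditions: Li (2.2 equiv), t-BuOH (1 equiv), NH3 (l)/THF, −78 → −33 °C; then MeI, −78 → −33 °C
Reagents that add atoms: iodomethane, CI
Why: Birch-type reductive alkylation of the enone: two electrons and one proton give the C3–C4 lithium enolate 14 with C5 protonated axially (5α-H, trans fusion, the usual outcome for 10-methyl octalones). The regiodefined enolate is then methylated at C4 from the α-face, away from the axial C10 methyl group, which leaves the homoprenyl chain axial (4β) as the target requires.

Step 9
Reactants: 15 9,9-ethylenedioxy-4α,10β-dimethyl-4β-(4-methylpent-3-en-1-yl)-5α-H-decalin-3-one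
Product: 18 4α,10β-dimethyl-4β-(4-methylpent-3-en-1-yl)-5α-H-decalin-9-one, via hydrazone 16 (not isolated), via deoxygenated ketal 17 (not isolated)
Conditions: N2H4·H2O, KOH, diethylene glycol, 130 → 200 °C; then, on the crude extract, PPTS, acetone/H2O, reflux
Reagents that add atoms: water, O
Why: Wolff–Kishner reduction (high-temperature glycol variant) removes the neopentyl C3 carbonyl through hydrazone 16 under basic conditions that the dioxolane and the isolated alkene tolerate; crude ketal 17 is then hydrolysed with a weak acid in wet acetone so that the trisubstituted alkene is not hydrated.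

Step 10
Reactants: 18 4α,10β-dimethyl-4β-(4-methylpent-3-en-1-yl)-5α-H-decalin-9-one
Product: 20 4α,8,10β-trimethyl-4β-(4-methylpent-3-en-1-yl)-5α-H-decalin-9-one (C8 epimers), via lithium enolate 19 (not isolated)
Conditions: LiN(i-Pr)2, THF, −78 °C; then MeI, −78 → 0 °C
Reagents that add atoms: iodomethane, CI
Why: The C9 ketone can enolize only towards C8 because C10 is quaternary, so the enolate alkylation is regiospecific; the configuration at C8 is irrelevant because that centre becomes trigonal in the next step.

Step 11
Reactants: 20 4α,8,10β-trimethyl-4β-(4-methylpent-3-en-1-yl)-5α-H-decalin-9-one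
Product: 22 4α,8,10β-trimethyl-4β-(4-methylpent-3-en-1-yl)-5α-H-decal-7-en-9-one, via silyl enol ether 21 (not isolated)
Conditions: LiN(i-Pr)2, Me3SiCl, THF, −78 → 0 °C; then Pd(OAc)2, MeCN, rt
Reagents that add atoms: none
Why: Saegusa–Ito oxidation: the only possible trimethylsilyl enol ether (C8=C9) is palladated at C8 by divalent palladium, and syn β-hydride elimination towards the ring hydrogen at C7 gives the conjugated endocyclic enone, any exocyclic isomer being funnelled to it by palladium hydride re-addition; the side-chain alkene should not react with Pd(OAc)2 at room temperature.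

Step 12
Reactants: 22 4α,8,10β-trimethyl-4β-(4-methylpent-3-en-1-yl)-5α-H-decal-7-en-9-one
Product: 23 7α,8α-epoxy-4α,8β,10β-trimethyl-4β-(4-methylpent-3-en-1-yl)-5α-H-decalin-9-one
Conditions: 30% H2O2, NaOH, MeOH, 0 °C → rt
Reagents that add atoms: hydrogen peroxide, OO
Why: Weitz–Scheffer epoxidation: hydroperoxide anion adds only to the electron-poor C7=C8 bond, leaving the side-chain alkene alone, and is expected to attack C7 axially on the α-face, opposite the C10 methyl group, so that closure gives the 7α,8α-epoxide.

Step 13
Reactants: 23 7α,8α-epoxy ketone
Product: 25 4α,8,10β-trimethyl-4β-(4-methylpent-3-en-1-yl)-5α-H-decal-8-en-7α-ol, via epoxy hydrazone 24 (not isolated)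
Conditions: N2H4·H2O, AcOH, MeOH, 0 °C → rt
Reagents that add atoms: none
Why: Wharton transposition: hydrazone 24 opens the epoxide to a vinyl diazene that loses N2, which moves the double bond to C8=C9 and leaves the oxygen on C7 with its configuration untouched (7α), as in the conversion of 2-methylcyclohexenone epoxides into transposed allylic alcohols.

Step 14
Reactants: 26 2-(5-bromo-2-methoxyphenyl)acetic acid
Product: 27 2-[2-methoxy-5-(methoxycarbonyl)phenyl]acetic acid
Conditions: Pd(OAc)2 (cat.), Xantphos, CO (1 atm), Et3N, MeOH, 70 °C
Reagents that add atoms: carbon monoxide, [C-]#[O+]; methanol, CO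
Why: Palladium-catalysed methoxycarbonylation of the aryl bromide (oxidative addition to zerovalent palladium, CO insertion, methanolysis of the acylpalladium); the acetic acid side chain is present as its unreactive triethylammonium carboxylate and is recovered on acidification.

Step 15
Reactants: 25 8-en-7α-ol; 27 2-[2-methoxy-5-(methoxycarbonyl)phenyl]acetic acid
Product: 28 4α,8,10β-trimethyl-4β-(4-methylpent-3-en-1-yl)-5α-H-decal-8-en-7β-yl 2-[2-methoxy-5-(methoxycarbonyl)phenyl]acetate
Conditions: PPh3, DIAD, THF, 0 °C → rt
Reagents that add atoms: none
Why: Mitsunobu esterification: the oxyphosphonium salt of the pseudo-axial 7α-alcohol is displaced by the arylacetate with SN2 inversion, giving the 7β-ester needed for suprafacial delivery to the β-face of C9; SN2' attack at C9 is disfavoured by the adjacent quaternary C10.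

Step 16
Reactants: 28 7β-yl arylacetate
Product: 31 2-[2-methoxy-5-(methoxycarbonyl)phenyl]-2-[4α,8,10β-trimethyl-4β-(4-methylpent-3-en-1-yl)-5α-H-decal-7-en-9β-yl]acetic acid (C11 epimers), via silyl ketene acetal 29 (not isolated), via trimethylsilyl ester 30 (not isolated)
Conditions: LiN(SiMe3)2, Me3SiCl, THF, −78 → 65 °C; then aq. NH4Cl
Reagents that add atoms: none
Why: Ireland–Claisen rearrangement: the arylacetate α-hydrogen is the only acidic C–H, so silyl ketene acetal 29 should form cleanly, and its [3,3] shift makes the C9–C11 bond on the face from which the C7–O bond departs (β), giving the 9β-substituent, 9α-H and the C7=C8 alkene; the configuration at C11 is of no consequence because that carbon becomes CH2.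

Step 17
Reactants: 31 2-aryl-2-(decal-7-en-9β-yl)acetic acid
Product: 33 methyl 4-methoxy-3-{[4α,8,10β-trimethyl-4β-(4-methylpent-3-en-1-yl)-5α-H-decal-7-en-9β-yl]methyl}benzoate, via thiohydroxamate ester 32 (not isolated)
Conditions: N-hydroxypyridine-2-thione, DCC, DMAP (cat.), CH2Cl2, dark, rt; then t-BuSH (excess), hν, rt
Reagents that add atoms: none
Why: Barton reductive decarboxylation: photolysis of ester 32 gives the acyloxy radical, loss of CO2 leaves a benzylic radical at C11 that abstracts hydrogen from the thiol; the conditions are neutral, C9 is not involved, and the only ring closure open to the radical (onto C7=C8) is a reversible three-membered one.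

Step 18
Reactants: 33 methyl 4-methoxy-3-(decalinylmethyl)benzoate
Product: 34 jaspic acid, 4-hydroxy-3-{[(1S,4aS,5R,8aS)-2,5,8a-trimethyl-5-(4-methylpent-3-en-1-yl)-1,4,4a,5,6,7,8,8a-octahydronaphthalen-1-yl]methyl}benzoic acid
Conditions: NaSEt, DMF, 130 °C; then 0.5 M HCl to pH 3, 0 °C
Reagents that add atoms: none
Why: Thiolate SN2 dealkylation cleaves the ester methyl and the aryl methyl ether in one operation under basic conditions, which avoids acid-promoted addition of the free phenol to the C7=C8 alkene; brief cold acidification only protonates the dianion.

## Compound list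

1 | diethyl malonate | CCOC(=O)CC(=O)OCC | starting material
2 | 5-bromo-2-methylpent-2-ene | CC(C)=CCCBr | starting material
3 | diethyl 2-(4-methylpent-3-en-1-yl)malonate | CCOC(=O)C(CCC=C(C)C)C(=O)OCC | intermediate
4 | ethyl 6-methylhept-5-enoate | CCOC(=O)CCCC=C(C)C | intermediate
5 | N-methoxy-N,6-dimethylhept-5-enamide | CON(C)C(=O)CCCC=C(C)C | intermediate
6 | vinylmagnesium bromide | C=C[Mg]Br | starting material
7 | bromomagnesium chelate of the tetrahedral vinyl adduct of 5 (formed in the flask) | CON(C)C(O[Mg]Br)(C=C)CCCC=C(C)C | intermediate
8 | 8-methylnona-1,7-dien-3-one | C=CC(=O)CCCC=C(C)C | intermediate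
9 | 2-methylcyclohexane-1,3-dione | CC1C(=O)CCCC1=O | starting material
10 | 2-methyl-2-(8-methyl-3-oxonon-7-en-1-yl)cyclohexane-1,3-dione | CC(C)=CCCCC(=O)CCC1(C)C(=O)CCCC1=O | intermediate
11 | cis-fused ketol: 5β-hydroxy-10β-methyl-4-(4-methylpent-3-en-1-yl)decalin-3,9-dione, C4 undefined (formed in the flask) | CC(C)=CCCC1C(=O)CC[C@]2(C)C(=O)CCC[C@]12O | intermediate
12 | (8aS)-8a-methyl-5-(4-methylpent-3-en-1-yl)-3,4,8,8a-tetrahydronaphthalene-1,6(2H,7H)-dione; (10S)-enedione | CC(C)=CCCC1=C2CCCC(=O)[C@@]2(C)CCC1=O | intermediate
13 | C9 ethylene ketal (spiro-1,3-dioxolane) of 12 | CC(C)=CCCC1=C2CCCC3(OCCO3)[C@@]2(C)CCC1=O | intermediate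
14 | lithium C3–C4 enolate of the reduced ketal, 5α-H (formed in the flask) | CC(C)=CCCC1=C(O[Li])CC[C@]2(C)C3(OCCO3)CCC[C@@H]12 | intermediate
15 | 9,9-ethylenedioxy-4α,10β-dimethyl-4β-(4-methylpent-3-en-1-yl)-5α-H-decalin-3-one | CC(C)=CCC[C@@]1(C)C(=O)CC[C@]2(C)C3(OCCO3)CCC[C@@H]12 | intermediate
16 | C3 hydrazone of 15 (formed in the flask) | CC(C)=CCC[C@@]1(C)C(=NN)CC[C@]2(C)C3(OCCO3)CCC[C@@H]12 | intermediate
17 | 9,9-ethylenedioxy-4α,10β-dimethyl-4β-(4-methylpent-3-en-1-yl)-5α-H-decalin (formed in the flask) | CC(C)=CCC[C@@]1(C)CCC[C@]2(C)C3(OCCO3)CCC[C@@H]12 | intermediate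
18 | 4α,10β-dimethyl-4β-(4-methylpent-3-en-1-yl)-5α-H-decalin-9-one | CC(C)=CCC[C@@]1(C)CCC[C@]2(C)C(=O)CCC[C@@H]12 | intermediate
19 | lithium C8–C9 enolate of 18 (formed in the flask) | CC(C)=CCC[C@@]1(C)CCC[C@]2(C)C(O[Li])=CCC[C@@H]12 | intermediate
20 | 4α,8,10β-trimethyl-4β-(4-methylpent-3-en-1-yl)-5α-H-decalin-9-one, C8 epimers | CC(C)=CCC[C@@]1(C)CCC[C@]2(C)C(=O)C(C)CC[C@@H]12 | intermediate
21 | C8=C9 trimethylsilyl enol ether of 20 (formed in the flask) | CC(C)=CCC[C@@]1(C)CCC[C@]2(C)C(O[Si](C)(C)C)=C(C)CC[C@@H]12 | intermediate
22 | 4α,8,10β-trimethyl-4β-(4-methylpent-3-en-1-yl)-5α-H-decal-7-en-9-one | CC(C)=CCC[C@@]1(C)CCC[C@]2(C)C(=O)C(C)=CC[C@@H]12 | intermediate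
23 | 7α,8α-epoxy-4α,8β,10β-trimethyl-4β-(4-methylpent-3-en-1-yl)-5α-H-decalin-9-one | CC(C)=CCC[C@@]1(C)CCC[C@]2(C)C(=O)[C@]3(C)O[C@@H]3C[C@@H]12 | intermediate
24 | C9 hydrazone of 23 (formed in the flask) | CC(C)=CCC[C@@]1(C)CCC[C@]2(C)C(=NN)[C@]3(C)O[C@@H]3C[C@@H]12 | intermediate
25 | 4α,8,10β-trimethyl-4β-(4-methylpent-3-en-1-yl)-5α-H-decal-8-en-7α-ol | CC(C)=CCC[C@@]1(C)CCC[C@]2(C)C=C(C)[C@H](O)C[C@@H]12 | intermediate
26 | 2-(5-bromo-2-methoxyphenyl)acetic acid | OC(=O)Cc1cc(Br)ccc1OC | starting material
27 | 2-[2-methoxy-5-(methoxycarbonyl)phenyl]acetic acid | OC(=O)Cc1cc(C(=O)OC)ccc1OC | intermediate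
28 | 7β-yl ester of 27 with the inverted alcohol of 25 (decal-8-en-7β-yl arylacetate) | CC(C)=CCC[C@@]1(C)CCC[C@]2(C)C=C(C)[C@@H](OC(=O)Cc3cc(C(=O)OC)ccc3OC)C[C@@H]12 | intermediate
29 | trimethylsilyl ketene acetal of 28 (formed in the flask) | CC(C)=CCC[C@@]1(C)CCC[C@]2(C)C=C(C)[C@@H](OC(O[Si](C)(C)C)=Cc3cc(C(=O)OC)ccc3OC)C[C@@H]12 | intermediate
30 | trimethylsilyl ester of 31 (formed in the flask) | CC(C)=CCC[C@@]1(C)CCC[C@]2(C)[C@@H](C(C(=O)O[Si](C)(C)C)c3cc(C(=O)OC)ccc3OC)C(C)=CC[C@@H]12 | intermediate
31 | 2-[2-methoxy-5-(methoxycarbonyl)phenyl]-2-[4α,8,10β-trimethyl-4β-(4-methylpent-3-en-1-yl)-5α-H-decal-7-en-9β-yl]acetic acid, C11 epimers | CC(C)=CCC[C@@]1(C)CCC[C@]2(C)[C@@H](C(C(=O)O)c3cc(C(=O)OC)ccc3OC)C(C)=CC[C@@H]12 | intermediate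
32 | N-acyloxypyridine-2-thione (thiohydroxamate) ester of 31 (formed in the flask) | CC(C)=CCC[C@@]1(C)CCC[C@]2(C)[C@@H](C(C(=O)On3ccccc3=S)c4cc(C(=O)OC)ccc4OC)C(C)=CC[C@@H]12 | intermediate
33 | methyl 4-methoxy-3-{[4α,8,10β-trimethyl-4β-(4-methylpent-3-en-1-yl)-5α-H-decal-7-en-9β-yl]methyl}benzoate | CC(C)=CCC[C@@]1(C)CCC[C@]2(C)[C@@H](Cc3cc(C(=O)OC)ccc3OC)C(C)=CC[C@@H]12 | intermediate
34 | jaspic acid | CC(C)=CCC[C@@]1(C)CCC[C@]2(C)[C@@H](Cc3cc(C(=O)O)ccc3O)C(C)=CC[C@@H]12 | target

## Step count and least certain steps

Total step count: 18. Longest linear sequence: 17 steps (steps 1–13 and 15–18, from 1 and 2 to 34); step 14 is a one-step branch.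

Step 6 (key step). Enamine formation on the substituted side of the chain ketone is slow, so discrimination between the enantiotopic carbonyls may be incomplete and the optical purity eroded; long heating with acid could also start attack of the side-chain alkene on an activated carbonyl. Fallback by resolution, setting out from 10 and returning at 18: pyrrolidine/AcOH in toluene at reflux should give the racemic enedione F1. Ketalization of its C9 carbonyl with (2R,3R)-butane-2,3-diol and TsOH should give two diastereomeric ketals, whose stereocentres lie next to C10 and which are to be separated by chromatography or crystallization into the (10S)-ketal F2 and the (10R)-ketal F3, which is discarded. F2 is carried through the conditions of step 8 to the methylated ketone F4, and through the conditions of step 9, by way of the deoxygenated chiral ketal F5 that is not isolated, to 18. The step count is unchanged.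

Step 13. Hydrazone formation at C9, a carbonyl flanked by the quaternary C10 and the fully substituted epoxide carbon C8, may be slow, so that opening of the epoxide at C7 by hydrazine overtakes the transposition. Fallback by radical fragmentation, from 23 to 25: NaBH4 in MeOH gives the epoxy alcohol F6 (C9 epimers), NaH/CS2/MeI gives the S-methyl xanthate F7, and Bu3SnH/AIBN generates a C9 radical that opens the adjacent epoxide to the C7 alkoxy radical, reduced to 25 with the 7α-oxygen retained.

Step 15. Elimination of the activated pseudo-axial alcohol to a diene, or partial loss of inversion through an allylic cation, may compete with SN2 displacement by the weakly nucleophilic carboxylate. Fallback by oxidation–reduction, from 25 to 28: Dess–Martin periodinane gives the 8-en-7-one F8, Luche reduction (NaBH4, CeCl3·7H2O) with axial hydride delivery from the α-face gives the 7β-alcohol F9, and Steglich esterification (DCC, DMAP) with 27 gives 28 with retention.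

Step 16. The [3,3] shift has to start from a pseudo-equatorial C7–O bond and form a bond on the β-face of C9 beside C10; if it is slow, the silyl ketene acetal may decompose (ketene loss, C-silylation) before it rearranges. Fallback by carbonylative cross-coupling, from 20 to 33, bypassing steps 11–17: KN(SiMe3)2/PhNTf2 should give the enol triflate F10, which has the same structure as A1. Pd(OAc)2/PPh3, CO, K3PO4 and [2-methoxy-5-(methoxycarbonyl)phenyl]boronic acid should then give the aryl enone F11. KN(SiMe3)2 at −78 °C followed by AcOH moves the alkene out of conjugation, with protonation of C9 from the α-face, to the 7-en-11-one F12. NaBH4/CeCl3·7H2O gives the benzylic alcohol F13, NaH/CS2/MeI gives its xanthate F14, and Barton–McCombie reduction (Bu3SnH, AIBN) gives 33. The weak points of this detour are the protonation face and the base sensitivity of F12.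

Step 17. The stabilised benzylic radical abstracts hydrogen from the thiol slowly, so that chain propagation may fail and the radical may instead be trapped at the thiocarbonyl sulfur of 32. Fallback by reductive single-electron fragmentation, from 31 to 33: N-hydroxyphthalimide and N,N'-diisopropylcarbodiimide give the redox-active ester F15, which with [Ru(bpy)3]Cl2 (cat.), Hantzsch ester and blue light loses phthalimide anion and CO2, the benzylic radical being reduced by the dihydropyridine.

## Further compounds

F1 | step 6 | racemic 8a-methyl-5-(4-methylpent-3-en-1-yl)-3,4,8,8a-tetrahydronaphthalene-1,6(2H,7H)-dione | CC(C)=CCCC1=C2CCCC(=O)C2(C)CCC1=O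
F2 | step 6 | (10S)-enedione C9 ketal with (2R,3R)-butane-2,3-diol | CC(C)=CCCC1=C2CCCC3(O[C@H](C)[C@@H](C)O3)[C@@]2(C)CCC1=O
F3 | step 6 | (10R)-enedione C9 ketal with (2R,3R)-butane-2,3-diol | CC(C)=CCCC1=C2CCCC3(O[C@H](C)[C@@H](C)O3)[C@]2(C)CCC1=O
F4 | step 6 | 4α,10β-dimethyl-4β-(4-methylpent-3-en-1-yl)-5α-H-decalin-3-one C9 ketal with (2R,3R)-butane-2,3-diol | CC(C)=CCC[C@@]1(C)C(=O)CC[C@]2(C)C3(O[C@H](C)[C@@H](C)O3)CCC[C@@H]12
F5 | step 6 | 4α,10β-dimethyl-4β-(4-methylpent-3-en-1-yl)-5α-H-decalin C9 ketal with (2R,3R)-butane-2,3-diol | CC(C)=CCC[C@@]1(C)CCC[C@]2(C)C3(O[C@H](C)[C@@H](C)O3)CCC[C@@H]12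
F6 | step 13 | 7α,8α-epoxy-4α,8β,10β-trimethyl-4β-(4-methylpent-3-en-1-yl)-5α-H-decalin-9-ol, C9 epimers | CC(C)=CCC[C@@]1(C)CCC[C@]2(C)C(O)[C@]3(C)O[C@@H]3C[C@@H]12
F7 | step 13 | O-(7α,8α-epoxy-decalin-9-yl) S-methyl xanthate of F6 | CC(C)=CCC[C@@]1(C)CCC[C@]2(C)C(OC(=S)SC)[C@]3(C)O[C@@H]3C[C@@H]12
F8 | step 15 | 4α,8,10β-trimethyl-4β-(4-methylpent-3-en-1-yl)-5α-H-decal-8-en-7-one | CC(C)=CCC[C@@]1(C)CCC[C@]2(C)C=C(C)C(=O)C[C@@H]12
F9 | step 15 | 4α,8,10β-trimethyl-4β-(4-methylpent-3-en-1-yl)-5α-H-decal-8-en-7β-ol | CC(C)=CCC[C@@]1(C)CCC[C@]2(C)C=C(C)[C@@H](O)C[C@@H]12
F10 | step 16 | 4α,8,10β-trimethyl-4β-(4-methylpent-3-en-1-yl)-5α-H-decal-8-en-9-yl trifluoromethanesulfonate | CC(C)=CCC[C@@]1(C)CCC[C@]2(C)C(OS(=O)(=O)C(F)(F)F)=C(C)CC[C@@H]12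
F11 | step 16 | methyl 4-methoxy-3-[(decal-8-en-9-yl)carbonyl]benzoate (8-en-11-one) | CC(C)=CCC[C@@]1(C)CCC[C@]2(C)C(C(=O)c3cc(C(=O)OC)ccc3OC)=C(C)CC[C@@H]12
F12 | step 16 | methyl 4-methoxy-3-[(decal-7-en-9β-yl)carbonyl]benzoate (7-en-11-one, 9α-H) | CC(C)=CCC[C@@]1(C)CCC[C@]2(C)[C@@H](C(=O)c3cc(C(=O)OC)ccc3OC)C(C)=CC[C@@H]12
F13 | step 16 | methyl 3-[(decal-7-en-9β-yl)(hydroxy)methyl]-4-methoxybenzoate, C11 epimers | CC(C)=CCC[C@@]1(C)CCC[C@]2(C)[C@@H](C(O)c3cc(C(=O)OC)ccc3OC)C(C)=CC[C@@H]12
F14 | step 16 | S-methyl xanthate of F13 | CC(C)=CCC[C@@]1(C)CCC[C@]2(C)[C@@H](C(OC(=S)SC)c3cc(C(=O)OC)ccc3OC)C(C)=CC[C@@H]12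
F15 | step 17 | N-hydroxyphthalimide ester of 31 | CC(C)=CCC[C@@]1(C)CCC[C@]2(C)[C@@H](C(C(=O)ON3C(=O)c4ccccc4C3=O)c5cc(C(=O)OC)ccc5OC)C(C)=CC[C@@H]12
A1 | alternative 1 | C9 enol triflate of the 8-methyl decalone | CC(C)=CCC[C@@]1(C)CCC[C@]2(C)C(OS(=O)(=O)C(F)(F)F)=C(C)CC[C@@H]12
A2 | alternative 1 | methyl 4-(methoxymethoxy)-3-(4,4,5,5-tetramethyl-1,3,2-dioxaborolan-2-yl)benzoate | COCOc1ccc(C(=O)OC)cc1B1OC(C)(C)C(C)(C)O1
A3 | alternative 1 | 8(9)-en-11-one aryl ketone | CC(C)=CCC[C@@]1(C)CCC[C@]2(C)C(C(=O)c3cc(C(=O)OC)ccc3OCOC)=C(C)CC[C@@H]12
A4 | alternative 2 | trans-hydrindanone with C4 and C10 quaternary and a 3-(tert-butyldimethylsilyloxy)propyl chain | CC(C)(C)[Si](C)(C)OCCC[C@@]1(C)CCC[C@]2(C)C(=O)CC[C@@H]12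
A5 | alternative 2 | C9–C7 trimethylsilyl enol ether of A4 | CC(C)(C)[Si](C)(C)OCCC[C@@]1(C)CCC[C@]2(C)C(O[Si](C)(C)C)=CC[C@@H]12
A6 | alternative 2 | trans-decalin 8-methyl-7-en-9-one | CC(C)(C)[Si](C)(C)OCCC[C@@]1(C)CCC[C@]2(C)C(=O)C(C)=CC[C@@H]12
A7 | alternative 3 | 1-(5-hydroxy-2,4-dimethylphenyl)but-3-en-2-one | C=CC(=O)Cc1cc(O)c(C)cc1C
A8 | alternative 3 | bicyclic cross-conjugated dienone with C3 ketone and quaternary C10 | O=C1C=C2CC(=O)CC[C@]2(C)C=C1C
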